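**Strategy.** The flavanone is disconnected at O1–C2 and C4–C4a, which splits it into a catechol and a C6–C3 cinnamoyl unit. Ring A (C4a–C5–C6–C7–C8–C8a) is a pentaoxygenated benzene whose only unsubstituted carbon is C4a, ortho to the O1 hydroxyl. Acylation can therefore occur only there, and of the two catechol oxygens only O1, never O8, can reach C2. The key step is one telescoped operation: Friedel–Crafts acylation of unprotected 3,4,5-trimethoxycatechol with 3,4-dimethoxycinnamoyl chloride gives the 2',3'-dihydroxychalcone, which a chiral bifunctional organocatalyst closes by a chalcone-isomerase-like 6-endo oxa-Michael addition to the (2S)-pyranone ring. No protecting groups are used.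

Key step: step 3

Assumption: the sense of induction of the cinchona-derived catalyst is not predicted here; the catalyst is used as the pseudoenantiomer that delivers 2S.

Step 1
Reactants: 1 3,4,5-trimethoxyphenol
Product: 3 3,4,5-trimethoxybenzene-1,2-diol, via o-quinone 2 (not isolated)
Conditions: IBX (1.1 equiv), DMF, rt, Ar; then aq Na2S2O4, rt, one pot
Reagents that add atoms: 2-iodoxybenzoic acid (IBX), O=C1OI(=O)(O)c2ccccc12
Why: IBX binds the phenol oxygen and delivers an oxygen atom intramolecularly to an ortho carbon (regioselective phenol-to-o-quinone oxidation; the two ortho positions of 1 are equivalent), and dithionite should reduce the quinone to the catechol before it can decompose.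

Step 2
Reactants: 4 (E)-3,4-dimethoxycinnamic acid
Product: 5 (E)-3,4-dimethoxycinnamoyl chloride
Conditions: (COCl)2 (1.2 equiv), cat. DMF, CH2Cl2, 0 °C to rt; evaporate, use crude
Reagents that add atoms: oxalyl chloride, ClC(=O)C(=O)Cl
Why: Acid chloride formation through the Vilsmeier-type chloroiminium catalyst gives only volatile by-products and should leave the E-alkene and the aryl methyl ethers untouched.

Step 3
Reactants: 3 3,4,5-trimethoxybenzene-1,2-diol; 5 (E)-3,4-dimethoxycinnamoyl chloride
Product: 7 (2S)-2-(3,4-dimethoxyphenyl)-8-hydroxy-5,6,7-trimethoxy-2,3-dihydro-4H-chromen-4-one, via chalcone 6 (not isolated)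
Conditions: (i) BF3·OEt2 (4 equiv), PhCl, 70 °C, Ar; cold aq NaOAc then NaHCO3 wash, azeotropic drying, no isolation; (ii) epi-9-amino-9-deoxyquinidine- or epi-9-amino-9-deoxyquinine-derived 3,5-bis(trifluoromethyl)phenyl thiourea (10 mol%, pseudoenantiomer giving 7), PhCl, 0 °C to rt, Ar
Reagents that add atoms: none
Why: BF3 activates acid chloride 5 as an acylium donor that attacks C4a, the only ring C–H of 3 and ortho/para to three oxygens, in a Friedel–Crafts acylation of the kind used to make 2'-hydroxychalcones from polymethoxyphenols and cinnamoyl chlorides, and the boron-bound 2'-oxygen cannot add to the enone, so the sequence should pause at chalcone 6. After the wash, the quinuclidine nitrogen of the bifunctional catalyst deprotonates the 2'-OH while its thiourea hydrogen-bonds to the enone carbonyl, and the phenoxide adds to C-β in a 6-endo-trig oxa-Michael closure of the pyranone ring, the laboratory counterpart of the chalcone isomerase reaction and a known organocatalytic cyclisation of 2'-hydroxychalcones. The new C2 stereocentre is under catalyst control: the chiral hydrogen-bonded ion pair exposes one face of the enone, and the catalyst pseudoenantiomer that gives 2S is used. Regioselectivity needs no control because C4a is the only free ring position, and the choice between the two hydroxyls is geometric, since only the 2'-OH can reach C-β through a six-membered ring; acylation must outrun conjugate C-alkylation (the path to a 4-aryldihydrocoumarin), which the acylium route under BF3 should secure. The 6'-methoxy group twists the chalcone carbonyl out of conjugation and so favours the closed flavanone, and the mild non-acidic second stage should keep the benzylic C2–O1 bond from reopening. Chromatography and recrystallisation should raise the enantiopurity if induction is incomplete.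

**Compound list**

1 | 3,4,5-trimethoxyphenol | COc1cc(O)cc(OC)c1OC | starting material
2 | 3,4,5-trimethoxy-1,2-benzoquinone | COC1=CC(=O)C(=O)C(OC)=C1OC | intermediate
3 | 3,4,5-trimethoxybenzene-1,2-diol | COc1cc(O)c(O)c(OC)c1OC | intermediate
4 | (E)-3,4-dimethoxycinnamic acid | COc1ccc(/C=C/C(=O)O)cc1OC | starting material
5 | (E)-3,4-dimethoxycinnamoyl chloride | COc1ccc(/C=C/C(=O)Cl)cc1OC | intermediate
6 | (E)-1-(2,3-dihydroxy-4,5,6-trimethoxyphenyl)-3-(3,4-dimethoxyphenyl)prop-2-en-1-one | COc1ccc(/C=C/C(=O)c2c(O)c(O)c(OC)c(OC)c2OC)cc1OC | intermediate
7 | (2S)-2-(3,4-dimethoxyphenyl)-8-hydroxy-5,6,7-trimethoxy-2,3-dihydro-4H-chromen-4-one | COc1ccc([C@@H]2CC(=O)c3c(c(O)c(OC)c(OC)c3OC)O2)cc1OC | target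

**Total step count:** 3
**Longest linear sequence:** 2 steps (1 → 3 → 7; the branch 4 → 5 is one step and joins at step 3)

**Steps most likely to fail**

1. Step 3 (key step). Enantiopurity may be eroded by poor facial selectivity in the oxa-Michael stage or by racemic background ring closure during the acylation stage and the wash; conjugate C-alkylation may also compete with acylation. The fallback sets out from 3 and 5 and forms the same two bonds without stereocontrol: BF3·OEt2 acylation followed in the same flask by NaOAc in refluxing ethanol should give the racemic flavanone F1. A kinetic resolution by Noyori–Ikariya asymmetric transfer hydrogenation (RuCl(p-cymene)(TsDPEN), HCO2H/Et3N), using the catalyst antipode that reduces the (2R)-ketone faster, should then convert the unwanted enantiomer into the (2R,4R)-cis-flavan-4-ol F2. Unreacted (S)-flavanone is separated by chromatography, and the fallback comes back to the route at 7.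

2. Step 1. Over-oxidation may occur, either by loss of methanol towards a p-quinone or by decomposition of the electron-rich o-quinone before it is reduced. The fallback sets out from 1: magnesium-mediated ortho-formylation (MgCl2, Et3N, paraformaldehyde, MeCN, reflux) should give 6-hydroxy-2,3,4-trimethoxybenzaldehyde F3. Dakin oxidation (30% H2O2, cat. H2SO4, aqueous THF) then proceeds through 6-hydroxy-2,3,4-trimethoxyphenyl formate F4, whose hydrolysis in situ gives the catechol, and the fallback comes back to the route at 3.

3. Step 2. The electron-rich acid chloride may hydrolyse, add HCl or oligomerise during concentration and transfer. The fallback sets out from 3 and 4 and avoids the acid chloride: Steglich esterification (DCC, cat. DMAP, CH2Cl2) should give 2-hydroxy-3,4,5-trimethoxyphenyl (E)-3-(3,4-dimethoxyphenyl)prop-2-enoate F5, possibly together with its regioisomer 6-hydroxy-2,3,4-trimethoxyphenyl (E)-3-(3,4-dimethoxyphenyl)prop-2-enoate F6. A Lewis-acid Fries rearrangement (BF3·OEt2, PhCl, 70 °C) should move the acyl group of either ester to the only free ring carbon, and the fallback comes back to the route at 6, which enters stage (ii) of step 3.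

**Further compounds**

F1 | step 3 | rac-2-(3,4-dimethoxyphenyl)-8-hydroxy-5,6,7-trimethoxy-2,3-dihydro-4H-chromen-4-one | COc1ccc(C2CC(=O)c3c(c(O)c(OC)c(OC)c3OC)O2)cc1OC
F2 | step 3 | (2R,4R)-2-(3,4-dimethoxyphenyl)-5,6,7-trimethoxychromane-4,8-diol | COc1ccc([C@H]2C[C@@H](O)c3c(c(O)c(OC)c(OC)c3OC)O2)cc1OC
F3 | step 1 | 6-hydroxy-2,3,4-trimethoxybenzaldehyde | O=Cc1c(O)cc(OC)c(OC)c1OC
F4 | step 1 | 6-hydroxy-2,3,4-trimethoxyphenyl formate | O=COc1c(O)cc(OC)c(OC)c1OC
F5 | step 2 | 2-hydroxy-3,4,5-trimethoxyphenyl (E)-3-(3,4-dimethoxyphenyl)prop-2-enoate | COc1ccc(/C=C/C(=O)Oc2cc(OC)c(OC)c(OC)c2O)cc1OC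
F6 | step 2 | 6-hydroxy-2,3,4-trimethoxyphenyl (E)-3-(3,4-dimethoxyphenyl)prop-2-enoate | COc1ccc(/C=C/C(=O)Oc2c(O)cc(OC)c(OC)c2OC)cc1OC
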